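All runs were computed for an exercise; noise was put on by code.

The constant we start from is that of the first step, in which substrate meets coupling partner and yields single product, which takes a second partner to give double product; the flasks and their readings are these:

| flask | substrate | coupling partner | remark | time |
|---|---|---|---|---|
| red | 0.080 M | 0.30 M | run made earlier |  |
| teal | 0.24 M | 0.30 M | run made earlier |  |
| delta | 0.12 M | 0.300 M |  | 5.0 h |
| eta | 0.12 M | 0.180 M |  | 5.0 h |

- red (time / h: double product / %, substrate / %): 0.250: 1, 91; 0.417: 6, 75; 0.667: 2, 67; 1.00: 11, 55; 2.00: 27, 35; 3.00: 35, 23
- teal (time / h: double product / %, substrate / %): 0.200: 0, 87; 0.667: 1, 70; 1.00: 8, 61; 1.50: 14, 50; 2.50: 20, 35; 3.00: 23, 35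

(standard deviation of a reading: 2 percentage points)

- the numbers in the tables scatter with a standard deviation of 2 percentage points
- a reading or a percentage of double product counts all its forms, free or not

We read the constant from the substrate of the red run at 1.00 h, with the scatter of that reading:

k = ln(charged/left) / (t · c(coupling partner)) = 0.0332 M⁻¹ min⁻¹

The bench rule holds the partner at its charge, the pseudo-first-order view, so that substrate left = exp(−k · c(coupling partner) · t). Red and teal share one partner charge, so at 3.00 h the rule gives 16.6% for both. Yet red read 23% and teal read 35%, a wider miss in the flask with the larger ratio c(substrate)/c(coupling partner): 0.800 in teal against 0.267 in red. Eta stands at 0.667, above red, so we do not trust the rule there.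

We assume instead that the partner falls by about one substrate charge over a run, and reckon with the working partner level, the mean of its start and end:

c_w = c(coupling partner) − c(substrate)/2

Teal then has 0.180 M, which gives 34.1% against the 35% read. For eta:

c_w = 0.120 M, substrate left = exp(−k · c_w · t) = 30.3%

- which of these holds the largest part of the substrate at the end of delta (double product / single product / substrate)
- which of these holds the largest part of the substrate at the end of eta (double product / single product / substrate)
- final double product in eta, as a percentage of the substrate charged

The forecast, which says of eta “partner runs low”, named double product for delta, single product for eta, and 23% of double product in eta.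

Delta ends with double product holding the largest part at 44.9%. Eta gives 22.9% of double product, crystals counted in, and substrate holds the largest part at 31.0%, against our 30.3%.

    substrate + coupling partner → single product (k = 0.0355 M⁻¹ min⁻¹)
    coupling partner + single product → double product (k = 0.0318 M⁻¹ min⁻¹)
    crystals ⇌ double product, rate k3*(cs3 - [double product]) while solid is left; crystals form when [double product] > cs3 (solubility = 3.70 mM, k = 0.140 min⁻¹)
    single product → decomposed reagent (k = 0.00357 min⁻¹)

The partner in eta ended at 0.0697 M, where our assumption put 0.0600 M. The same flask charged with 0.030 M of substrate has c_w = 0.165 M, which reckons 19.3% of substrate left, and that flask held 18.4%.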